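**Strategy.** The route rests on one disconnection: the bond between the bridging CH2 and cyclopentane C-1′, together with a temporary ether bond from the C-5 enol oxygen of the six-membered trione ring to the carbinol carbon C-2′. The feature used is the chain O–C5=C4–CH2–C1′–C2′(CH3)–O with CH2 and O cis on the five-membered ring, a latent cis-fused dihydropyran. An inverse-demand oxa-Diels–Alder reaction of an α-methylene acyl-triketone (a 1-oxadiene with the quaternary centre already set, made in situ from the triketone and formaldehyde) with the ring alkene of a silyl-masked (R)-methylcyclopentene forms both bonds and both new stereocentres at once; hydroxide later reopens the pyran.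

Key step: step 10

Assumption 1: the (S,S)-antipode of the N-spiro binaphthyl ammonium catalyst is taken to give the (S)-diester 10; if its sense of induction is the reverse, the (R,R)-antipode is used and nothing else changes.
Assumption 2: CIP descriptors of the quaternary carbon refer to the tautomers drawn in the compound list; its spatial arrangement is the same from 10 to 21.

**Cyclopentene arm**

Step 1
Reactants: 1 (R)-(+)-α-terpineol
Product: 2 α-terpinyl triethylsilyl ether, triethyl({2-[(1R)-4-methylcyclohex-3-en-1-yl]propan-2-yl}oxy)silane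
Conditions: TESOTf, 2,6-lutidine, CH2Cl2, −78 → 0 °C
Reagents that add atoms: triethylsilyl trifluoromethanesulfonate, CC[Si](CC)(CC)OS(=O)(=O)C(F)(F)F
Why: O-silylation with a silyl triflate and a hindered pyridine base works on tertiary alcohols; the ether masks the hydroxyl through the ozonolysis and aldol steps and later serves as the face-blocking group, and the stereocentre is not involved.

Step 2
Reactants: 2 α-terpinyl triethylsilyl ether
Product: 3 (3R)-6-oxo-3-[2-(triethylsilyloxy)propan-2-yl]heptanal
Conditions: O3, CH2Cl2–MeOH, NaHCO3, −78 °C; then Me2S, −78 °C → rt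
Reagents that add atoms: ozone, [O-][O+]=O
Why: Ozonolysis with reductive work-up cleaves the only C=C bond to a methyl ketone and an aldehyde; the buffered medium spares the silyl ether, and the stereocentre (β to the aldehyde) carries no acidic hydrogen.

Step 3
Reactants: 3 keto aldehyde
Product: 4 (5R)-2-methyl-5-[2-(triethylsilyloxy)propan-2-yl]cyclopent-1-ene-1-carbaldehyde
Conditions: piperidine (0.3 equiv), AcOH (0.3 equiv), toluene, 80 °C, 4 Å MS
Reagents that add atoms: none
Why: Amine-catalysed intramolecular aldol condensation: the aldehyde-derived enamine attacks the methyl ketone to close the five-membered ring and dehydration gives the conjugated enal; the stereocentre is α to neither carbonyl and cannot epimerise.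

Step 4
Reactants: 4 cyclopentene carbaldehyde
Product: 5 triethyl({2-[(1R)-3-methylcyclopent-2-en-1-yl]propan-2-yl}oxy)silane
Conditions: RhCl(PPh3)3 (1.05 equiv), PhCN, 130 °C
Reagents that add atoms: none
Why: Tsuji–Wilkinson decarbonylation (oxidative addition into the formyl C–H bond, CO de-insertion, reductive elimination) replaces CHO by H with the double bond kept in place; rhodium is used stoichiometrically because the carbonyl complex formed does not turn over at this temperature.

**Triketone arm**

Step 5
Reactants: 6 methyl Meldrum's acid (2,2,5-trimethyl-1,3-dioxane-4,6-dione)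
Product: 7 3-tert-butoxy-2-methyl-3-oxopropanoic acid (racemic, configurationally labile CH)
Conditions: t-BuOH, toluene, reflux
Reagents that add atoms: tert-butanol, CC(C)(C)O
Why: Thermal alcoholysis of the Meldrum's acid ring with loss of acetone gives the malonic half ester.

Step 6
Reactants: 7 mono-tert-butyl methylmalonate
Product: 8 1-tert-butyl 3-(2,2-diphenylethyl) 2-methylpropanedioate (racemic, labile CH)
Conditions: 2,2-diphenylethanol, DCC, DMAP (cat.), CH2Cl2, 0 °C → rt
Reagents that add atoms: 2,2-diphenylethanol, OCC(c1ccccc1)c1ccccc1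
Why: Steglich esterification of the free acid with a primary alcohol gives a mixed diester whose two ester groups differ in bulk and in cleavage chemistry.

Step 7
Reactants: 8 mixed methylmalonate; 9 prenyl bromide (1-bromo-3-methylbut-2-ene)
Product: 10 1-tert-butyl 3-(2,2-diphenylethyl) (2S)-2-methyl-2-(3-methylbut-2-en-1-yl)propanedioate
Conditions: (S,S)-3,4,5-trifluorophenyl-NAS bromide (5 mol %), 50% aq KOH, toluene, −40 °C
Reagents that add atoms: prenyl bromide (9), CC(C)=CCBr
Why: Enantioselective phase-transfer alkylation of an α-methylmalonate carrying one tert-butyl and one aryl-rich ester: the chiral ammonium cation pairs with the enolate and shields one face, SN2 attack on the primary allylic bromide gives the linear prenyl group, and the quaternary stereocentre (later C-6 of the target) is set by the catalyst.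

Step 8
Reactants: 10 quaternary mixed diester
Product: 11 (2R)-2-[(2,2-diphenylethoxy)carbonyl]-2,5-dimethylhex-4-enoic acid
Conditions: TMSOTf, 2,6-lutidine, CH2Cl2, 0 °C; then aqueous pH 5 buffer
Reagents that add atoms: none
Why: Silyl-triflate-mediated tert-butyl ester cleavage (O-silylation, loss of isobutene, hydrolysis of the silyl ester) runs under buffered aprotic conditions, which avoids acid-induced lactonisation onto the prenyl alkene and leaves the primary ester; the quaternary centre has no α-hydrogen and cannot racemise.

Step 9
Reactants: 11 half ester acid; 12 5-methylhexane-2,4-dione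
Product: 15 (2R)-5-hydroxy-2-methyl-2-(3-methylbut-2-en-1-yl)-4-(2-methylpropanoyl)cyclohex-4-ene-1,3-dione, via acyl imidazolide 13 (not isolated), via triketo ester 14 (not isolated)
Conditions: CDI, THF, rt; add to the dianion of 12 (12 3 equiv, LDA 6 equiv, THF, −78 → 0 °C); then NaOMe, MeOH, 50 °C; aq HCl work-up
Reagents that add atoms: none
Why: The acyl imidazolide C-acylates the more reactive terminal carbanion of the β-diketone dianion, and methoxide then drives a Claisen (Dieckmann-type) closure of the doubly activated internal carbon onto the remaining ester to the stabilised triketone anion; the former acid carbon becomes the ring carbonyl next to CH2 and the former ester carbon the one next to the acyl-bearing carbon, so the configuration of 11 maps directly onto 15.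

**Key step and endgame**

Step 10
Reactants: 15 acyl triketone; 16 formaldehyde (as paraformaldehyde); 5 silyl-masked cyclopentene
Product: 18 (1R,3aR,5R,9aS)-8-hydroxy-3a,5-dimethyl-5-(3-methylbut-2-en-1-yl)-7-(2-methylpropanoyl)-1-[2-(triethylsilyloxy)propan-2-yl]-1,2,3,3a,9,9a-hexahydrocyclopenta[b]chromen-6(5H)-one, via methylene triketone 17 (not isolated)
Conditions: (CH2O)n (3 equiv), ethylenediammonium diacetate (20 mol %), 5 (1.5 equiv), 1,4-dioxane, 80 °C, slow addition of 15
Reagents that add atoms: formaldehyde (16), C=O
Why: Knoevenagel condensation of the C-6 methylene of 15 with formaldehyde gives the α-methylene triketone 17, whose exocyclic C=C and C-1 carbonyl act as an electron-poor 1-oxadiene that adds to the electron-rich trisubstituted alkene of 5 in a concerted but asynchronous inverse-demand [4+2] cycloaddition (C–C bond formation ahead of C–O). The closest known reaction type is the domino Knoevenagel/oxa-Diels–Alder reaction of cyclic β-di- and β-triketones with formaldehyde and unactivated terpene alkenes. The dihydropyran is closed as a six-membered ring in this single suprafacial cycloaddition, which makes the ring fusion cis, so CH2 and O end up on the same face of the cyclopentane. Both new stereocentres (C-9a and C-3a) are controlled by the existing stereocentre C-1: its quaternary CMe2OTES group blocks one face, so both bonds form anti to it. The step needs regioselectivity (oxygen to the methyl-bearing carbon, secured by the alkene polarisation, which places the developing positive charge on the tertiary carbon), chemoselectivity against conjugate addition of a second molecule of 15 (secured by slow addition of 15 to excess alkene) and absence of a competing isopropenyl alkene (secured by carrying it as the silyloxy-isopropyl group). The hydrogen-bonded acyl enol leaves the C-1 carbonyl as the diene terminus, and a pyran closed on the other enol oxygen would lead to the same target after step 13.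

Step 11
Reactants: 18 silylated pyran adduct
Product: 19 (1R,3aR,5R,9aS)-8-hydroxy-1-(2-hydroxypropan-2-yl)-3a,5-dimethyl-5-(3-methylbut-2-en-1-yl)-7-(2-methylpropanoyl)-1,2,3,3a,9,9a-hexahydrocyclopenta[b]chromen-6(5H)-one
Conditions: HF·pyridine, pyridine, THF, 0 °C → rt
Reagents that add atoms: none
Why: Fluoride cleaves the Si–O bond under pyridine-buffered conditions that leave the vinylogous ester, the enol and the prenyl alkene untouched.

Step 12
Reactants: 19 tertiary alcohol
Product: 20 (1R,3aR,5R,9aS)-8-hydroxy-3a,5-dimethyl-5-(3-methylbut-2-en-1-yl)-7-(2-methylpropanoyl)-1-(prop-1-en-2-yl)-1,2,3,3a,9,9a-hexahydrocyclopenta[b]chromen-6(5H)-one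
Conditions: Burgess reagent (3 equiv), toluene, 50 °C
Reagents that add atoms: none
Why: The Burgess reagent converts the tertiary alcohol into a sulfamate that undergoes syn-elimination; loss of one of six methyl hydrogens should be preferred over the single ring methine hydrogen (which would give a strained tetrasubstituted exocyclic alkene next to the ring fusion), the ring carbinol is protected as the pyran ether, and the hydrogen-bonded enol is a poor nucleophile (any sulfamate formed there is cleaved in step 13).

Step 13
Reactants: 20 isopropenyl pyran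
Product: 21 target, (6R)-3,5-dihydroxy-4-{[(1S,2R,5R)-2-hydroxy-2-methyl-5-(prop-1-en-2-yl)cyclopentyl]methyl}-6-methyl-6-(3-methylbut-2-en-1-yl)-2-(2-methylpropanoyl)cyclohexa-2,4-dien-1-one
Conditions: KOH (10 equiv), DMSO–H2O 4:1, 70 °C; then 1 M HCl to pH 4, 0 °C
Reagents that add atoms: potassium hydroxide, [K+].[OH-]
Why: Hydroxide adds to C-4a, the β-carbon of the vinylogous ester, and expels the tertiary alkoxide (conjugate addition–elimination, as in the base-induced opening of chromones and other β-alkoxy enones), so the sp2 C–O bond breaks while the carbinol C–O bond and its configuration stay intact; formation of the doubly ionised acyl-trione makes the opening irreversible until the careful acidification.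

**Compound list**

1 | (R)-(+)-α-terpineol | CC1=CC[C@@H](CC1)C(C)(C)O | starting material
2 | triethyl({2-[(1R)-4-methylcyclohex-3-en-1-yl]propan-2-yl}oxy)silane | CC1=CC[C@@H](CC1)C(C)(C)O[Si](CC)(CC)CC | intermediate
3 | (3R)-6-oxo-3-[2-(triethylsilyloxy)propan-2-yl]heptanal | CC(=O)CC[C@H](CC=O)C(C)(C)O[Si](CC)(CC)CC | intermediate
4 | (5R)-2-methyl-5-[2-(triethylsilyloxy)propan-2-yl]cyclopent-1-ene-1-carbaldehyde | CC1=C(C=O)[C@@H](CC1)C(C)(C)O[Si](CC)(CC)CC | intermediate
5 | triethyl({2-[(1R)-3-methylcyclopent-2-en-1-yl]propan-2-yl}oxy)silane | CC(C)(O[Si](CC)(CC)CC)[C@@H]1CCC(C)=C1 | intermediate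
6 | 2,2,5-trimethyl-1,3-dioxane-4,6-dione (methyl Meldrum's acid) | CC1C(=O)OC(C)(C)OC1=O | starting material
7 | 3-tert-butoxy-2-methyl-3-oxopropanoic acid (racemic) | CC(C(=O)O)C(=O)OC(C)(C)C | intermediate
8 | 1-tert-butyl 3-(2,2-diphenylethyl) 2-methylpropanedioate (racemic) | CC(C(=O)OC(C)(C)C)C(=O)OCC(c1ccccc1)c1ccccc1 | intermediate
9 | prenyl bromide (1-bromo-3-methylbut-2-ene) | CC(C)=CCBr | starting material
10 | 1-tert-butyl 3-(2,2-diphenylethyl) (2S)-2-methyl-2-(3-methylbut-2-en-1-yl)propanedioate | CC(C)(C)OC(=O)[C@@](C)(CC=C(C)C)C(=O)OCC(c1ccccc1)c1ccccc1 | intermediate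
11 | (2R)-2-[(2,2-diphenylethoxy)carbonyl]-2,5-dimethylhex-4-enoic acid | OC(=O)[C@@](C)(CC=C(C)C)C(=O)OCC(c1ccccc1)c1ccccc1 | intermediate
12 | 5-methylhexane-2,4-dione | CC(=O)CC(=O)C(C)C | starting material
13 | 2,2-diphenylethyl (2R)-2-(1H-imidazole-1-carbonyl)-2,5-dimethylhex-4-enoate (formed in situ) | O=C(n1ccnc1)[C@@](C)(CC=C(C)C)C(=O)OCC(c1ccccc1)c1ccccc1 | intermediate
14 | 2,2-diphenylethyl (2R)-2,8-dimethyl-2-(3-methylbut-2-en-1-yl)-3,5,7-trioxononanoate (formed in situ) | CC(C)C(=O)CC(=O)CC(=O)[C@@](C)(CC=C(C)C)C(=O)OCC(c1ccccc1)c1ccccc1 | intermediate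
15 | (2R)-5-hydroxy-2-methyl-2-(3-methylbut-2-en-1-yl)-4-(2-methylpropanoyl)cyclohex-4-ene-1,3-dione | CC(C)C(=O)C1=C(O)CC(=O)[C@@](C)(CC=C(C)C)C1=O | intermediate
16 | formaldehyde (used as paraformaldehyde) | C=O | starting material
17 | (2R)-5-hydroxy-2-methyl-6-methylidene-2-(3-methylbut-2-en-1-yl)-4-(2-methylpropanoyl)cyclohex-4-ene-1,3-dione (formed in situ) | C=C1C(=O)[C@@](C)(CC=C(C)C)C(=O)C(C(=O)C(C)C)=C1O | intermediate
18 | (1R,3aR,5R,9aS)-8-hydroxy-3a,5-dimethyl-5-(3-methylbut-2-en-1-yl)-7-(2-methylpropanoyl)-1-[2-(triethylsilyloxy)propan-2-yl]-1,2,3,3a,9,9a-hexahydrocyclopenta[b]chromen-6(5H)-one | CC(C)(O[Si](CC)(CC)CC)[C@@H]1CC[C@@]2(C)OC3=C(C[C@@H]12)C(O)=C(C(=O)C(C)C)C(=O)[C@]3(C)CC=C(C)C | intermediate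
19 | (1R,3aR,5R,9aS)-8-hydroxy-1-(2-hydroxypropan-2-yl)-3a,5-dimethyl-5-(3-methylbut-2-en-1-yl)-7-(2-methylpropanoyl)-1,2,3,3a,9,9a-hexahydrocyclopenta[b]chromen-6(5H)-one | CC(C)(O)[C@@H]1CC[C@@]2(C)OC3=C(C[C@@H]12)C(O)=C(C(=O)C(C)C)C(=O)[C@]3(C)CC=C(C)C | intermediate
20 | (1R,3aR,5R,9aS)-8-hydroxy-3a,5-dimethyl-5-(3-methylbut-2-en-1-yl)-7-(2-methylpropanoyl)-1-(prop-1-en-2-yl)-1,2,3,3a,9,9a-hexahydrocyclopenta[b]chromen-6(5H)-one | C=C(C)[C@@H]1CC[C@@]2(C)OC3=C(C[C@@H]12)C(O)=C(C(=O)C(C)C)C(=O)[C@]3(C)CC=C(C)C | intermediate
21 | (6R)-3,5-dihydroxy-4-{[(1S,2R,5R)-2-hydroxy-2-methyl-5-(prop-1-en-2-yl)cyclopentyl]methyl}-6-methyl-6-(3-methylbut-2-en-1-yl)-2-(2-methylpropanoyl)cyclohexa-2,4-dien-1-one | C=C(C)[C@@H]1CC[C@@](C)(O)[C@H]1CC1=C(O)[C@@](C)(CC=C(C)C)C(=O)C(C(=O)C(C)C)=C1O | target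

**Step count**

Total: 13 steps. Longest linear sequence: 9 steps (steps 5–13, from methyl Meldrum's acid); the cyclopentene arm (steps 1–4) joins at step 10.

**Steps most likely to fail**

Step 10. The heterodiene 17 may be consumed by conjugate addition of a second molecule of 15 (methylene-bridged dimer) faster than it adds to the hindered alkene, or the addition may not occur fully anti to the silyloxy-isopropyl group. The fallback separates the generation of the heterodiene from the condensation. It sets out from 15: a Mannich reaction with morpholine and aqueous formaldehyde (EtOH, rt) should give the morpholinomethyl triketone F1, isolable as its zwitterion. Heating F1 with 5 (toluene, 100 °C, 1 equiv AcOH) should release 17 by elimination of morpholine in the absence of free 15, so that the cycloaddition is the only productive pathway. The fallback comes back to the route at 18.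

Step 13. Addition of hydroxide to the hindered enol-ether carbon of the already deprotonated substrate may be too slow, and at forcing temperature retro-Claisen loss of the 2-methylpropanoyl group may compete. The fallback replaces the charged oxygen nucleophile by a neutral amine under buffered conditions that keep the enol protonated. It sets out from 20: pyrrolidinium acetate in EtOH at 70 °C should exchange the tertiary alkoxy group by conjugate addition–elimination and give the ring-opened vinylogous amide F2. Hydrolysis of F2 with 1 M HCl in THF at rt should then give the enol, and the fallback comes back to the route at 21.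

Step 12. Elimination may also remove the ring methine hydrogen (isopropylidene isomer), and the acidic enol may consume the dehydrating agent. The fallback caps the enol and changes the elimination mechanism from syn (sulfamate) to anti (E2 of a chlorosulfite with pyridine as base), which favours the exposed methyl hydrogens. It sets out from 19: O-acetylation of the enol (AcCl, Et3N, CH2Cl2, −20 °C, tertiary alcohol untouched) should give the enol acetate F3. SOCl2/pyridine (CH2Cl2, −30 °C) should then give the isopropenyl enol acetate F4. F4 is submitted to the conditions of step 13, where hydroxide removes the acetate and opens the pyran, so the fallback comes back to the route at 21.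

**Further compounds**

F1 | step 10 | (6R)-3,5-dihydroxy-6-methyl-6-(3-methylbut-2-en-1-yl)-2-(2-methylpropanoyl)-4-(morpholin-4-ylmethyl)cyclohexa-2,4-dien-1-one | CC(C)C(=O)C1=C(O)C(CN2CCOCC2)=C(O)[C@@](C)(CC=C(C)C)C1=O
F2 | step 13 | (6R)-3-hydroxy-4-{[(1S,2R,5R)-2-hydroxy-2-methyl-5-(prop-1-en-2-yl)cyclopentyl]methyl}-6-methyl-6-(3-methylbut-2-en-1-yl)-2-(2-methylpropanoyl)-5-(pyrrolidin-1-yl)cyclohexa-2,4-dien-1-one | C=C(C)[C@@H]1CC[C@@](C)(O)[C@H]1CC1=C(N2CCCC2)[C@@](C)(CC=C(C)C)C(=O)C(C(=O)C(C)C)=C1O
F3 | step 12 | (1R,3aR,5R,9aS)-1-(2-hydroxypropan-2-yl)-3a,5-dimethyl-5-(3-methylbut-2-en-1-yl)-7-(2-methylpropanoyl)-6-oxo-1,2,3,3a,5,6,9,9a-octahydrocyclopenta[b]chromen-8-yl acetate | CC(C)(O)[C@@H]1CC[C@@]2(C)OC3=C(C[C@@H]12)C(OC(C)=O)=C(C(=O)C(C)C)C(=O)[C@]3(C)CC=C(C)C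
F4 | step 12 | (1R,3aR,5R,9aS)-3a,5-dimethyl-5-(3-methylbut-2-en-1-yl)-7-(2-methylpropanoyl)-6-oxo-1-(prop-1-en-2-yl)-1,2,3,3a,5,6,9,9a-octahydrocyclopenta[b]chromen-8-yl acetate | C=C(C)[C@@H]1CC[C@@]2(C)OC3=C(C[C@@H]12)C(OC(C)=O)=C(C(=O)C(C)C)C(=O)[C@]3(C)CC=C(C)C
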